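All constants were drawn at random within sensible limits; what happens was integrated by code.

The trap in these flasks was to give open intermediate a single half-life, since the substrate charge is ten times the second catalyst.

| flask | substrate | reagent | free catalyst | second catalyst | time | remark |
|---|---|---|---|---|---|---|
| Thursday's | 0.13 M | 0.390 M | 13 mM | 13 mM | 5.0 min | everything together at the start |
| Saturday's | 0.13 M | 0.390 M (fed, over 4.0 min) | 13 mM | 13 mM | 5.0 min | all else is in the flask from the start; the feed brings no volume worth counting |
| Sunday's | 0.13 M (fed, over 4.0 min) | 0.390 M | 13 mM | 13 mM | 5.0 min | all else is in the flask from the start; the feed brings no volume worth counting |

    substrate + free catalyst → free catalyst + open intermediate (k1 = 3.4 /M/s)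
    second catalyst + open intermediate ⇌ catalyst intermediate (K2 = 15 /M, k2 = 78 /M/s)
    reagent + catalyst intermediate → second catalyst + target (k3 = 0.48 /M/s)

1. the best flask by amount of target, in percent of the substrate charged; "all alike" if 1.5 percentage points covers them all (Thursday's / Saturday's / Sunday's / all alike)
2. amount of target at the end, in percent of the substrate charged, Thursday's
3. amount of target at the end, in percent of the substrate charged, Saturday's
4. amount of target at the end, in percent of the substrate charged, Sunday's

**Turnover budget.** Catalyst intermediate fell apart faster than reagent consumed it, so I held the second step at equilibrium and took the last step as rate-limiting. The bound share of second catalyst then reached 0.5 at 0.0667 M of open intermediate. Integrating that rate in closed form gave my rule: the amount turned, plus 0.0667 M times the ln of open intermediate at start over end, equals the turnover budget, which is the pace at full binding multiplied by the working time.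

**Two extremes.** In each reckoning of the target I put the whole amount present as the amount turned. With reagent held at its charge and substrate opened at once, Thursday's budget was 0.730 M, and I reckoned 0.0123% of the substrate charged left unturned. With reagent held at what remains after the whole substrate has reacted, the pace was 1.62 mM/s. Taking off the mean opening wait of 22.6 s gave a budget of 0.450 M and target 99.2%. Thursday's real reagent starts at the upper value and falls to the lower, so I expected the flask between them.

**Fed flasks.** Keeping the low pace, I charged Saturday's reagent a mean delay of 0.5 of the feed time, so its budget was 0.292 M and target 91.2%. Sunday's feed of 0.542 mM/s ran below the pace, so I reckoned about 0.0457 M unturned when it stopped, against a remaining budget of 0.0973 M. That gave target 83.8%. My best flask was Thursday's.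

**The forecast.** It named Thursday's, with 99% for Thursday's, 93% for Saturday's and 88% for Sunday's, on the ground that “Sunday's loses most because its intermediate stays far below saturation while the last of the substrate arrives late”. Its fed flasks stood above my low figures.

**The flasks.** The simulation gave 99.2% for Thursday's, 93.4% for Saturday's and 87.7% for Sunday's, with Thursday's best, as the forecast said. Sunday's still held 10.0% as open intermediate after 5.00 min, and its target reached 100% after 50.0 min. Thursday's open intermediate of 0.647% puts the rule's left side at 0.465 M, just above the low budget. Thursday's flask read at 2.0 min held 19.8% as open intermediate, which needs 0.212 M. Its budget, with reagent taken midway between the charge and the 74.4% then left, was 0.207 M, and that flask held target 76.9%.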